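**Retrosynthetic overview**

- The target flavanone is unmasked from its bis-silyl ether with buffered fluoride. The C4 ketone is traced back to the C4 methyl ether of a 4-methoxyflavan (hydrolysis, then oxidation).
- The route rests on ring C, the O1–C2–C3–C4 chain fused to ring A at C4a/C8a. Cutting O1–C2 and C3–C4 gives the oxa-diene O1=C8a–C4a=C4 of an ortho-quinone methide drawn from a ring A salicylaldehyde, and the C2=C3 alkene of a ring B styrene. The two are joined by a catalytic asymmetric hetero-[4+2] cycloaddition.
- The salicylaldehyde comes from 2,4,6-trihydroxybenzaldehyde by C-prenylation, 4-O-methylation and silylation of the less hindered ortho hydroxyl. The styrene comes from isovanillin by silylation and Wittig methylenation.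
- Ring order: rings A and B are bought. Ring C is the only ring made, in the cycloaddition, which also sets C2.

Key step: step 6

Remark on the chemistry (assumption): the sense of induction of the chiral acid cannot be predicted with confidence, so the catalyst antipode that delivers 2S is chosen after a test run; a 2,4-trans adduct formed in the cycloaddition itself could carry the opposite C2 configuration, so only the purified 2,4-cis adduct is carried on unless the trans isomer is shown to be 2S as well.

**Route**

Step 1
Reactants: 1 2,4,6-trihydroxybenzaldehyde; 2 prenyl bromide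
Product: 3 2,4,6-trihydroxy-3-prenylbenzaldehyde
Conditions: DBU (1.0 equiv), THF, 0 °C → rt; 1 in slight excess
Reagents that add atoms: none
Why: Base-mediated C-alkylation of a phloroglucinol-type phenoxide (SN2 on the allylic bromide), in which the ambident para-phenoxide reacts at a ring carbon between two oxygens; the two open ring carbons are equivalent, so only one mono-C-prenyl isomer can form, and the slight excess of 1 should limit double prenylation.

Step 2
Reactants: 3 2,4,6-trihydroxy-3-prenylbenzaldehyde
Product: 4 2,6-dihydroxy-4-methoxy-3-prenylbenzaldehyde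
Conditions: Me2SO4 (1.0 equiv), K2CO3 (1.0 equiv), acetone, 0 °C → rt
Reagents that add atoms: dimethyl sulfate, COS(=O)(=O)OC
Why: Williamson-type O-methylation in which the C4 hydroxyl, para to the formyl group, is the most acidic and the only one not tied to the carbonyl by a hydrogen bond, so one equivalent of a hard methylating agent should go to O4 (dimethyl sulfate is preferred to MeI to suppress C-methylation at the remaining ring CH).

Step 3
Reactants: 4 2,6-dihydroxy-4-methoxy-3-prenylbenzaldehyde
Product: 5 2-hydroxy-4-methoxy-3-prenyl-6-(triisopropylsilyloxy)benzaldehyde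
Conditions: TIPSCl (1.05 equiv), imidazole, DMF, 0 °C → rt
Reagents that add atoms: triisopropylsilyl chloride, CC(C)[Si](Cl)(C(C)C)C(C)C
Why: Phenol silylation under steric control, since the C6 hydroxyl has only a ring CH as its second neighbour whereas the C2 hydroxyl is wedged between the formyl group and the prenyl CH2, so the bulky silyl chloride should react at O6 and leave the C2 hydroxyl hydrogen-bonded to the carbonyl.

Step 4
Reactants: 6 isovanillin
Product: 7 4-methoxy-3-(triisopropylsilyloxy)benzaldehyde
Conditions: TIPSCl, imidazole, DMF, rt
Reagents that add atoms: triisopropylsilyl chloride, CC(C)[Si](Cl)(C(C)C)C(C)C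
Why: Standard silylation of an unhindered phenol, which masks the only acidic group before the ylide step and the acid-catalysed key step.

Step 5
Reactants: 7 4-methoxy-3-(triisopropylsilyloxy)benzaldehyde
Product: 8 4-methoxy-3-(triisopropylsilyloxy)styrene
Conditions: Ph3PCH3Br, KOtBu (slightly less than the salt), THF, 0 °C → rt
Reagents that add atoms: methyltriphenylphosphonium bromide, C[P+](c1ccccc1)(c1ccccc1)c1ccccc1.[Br-]
Why: Wittig methylenation of an aryl aldehyde with the non-stabilised ylide, and the aryl silyl ether should survive because no free alkoxide remains once the ylide is formed.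

Step 6
Reactants: 5 2-hydroxy-4-methoxy-3-prenyl-6-(triisopropylsilyloxy)benzaldehyde; 8 4-methoxy-3-(triisopropylsilyloxy)styrene
Product: 11 (2S,4S)-4,7-dimethoxy-2-[4-methoxy-3-(triisopropylsilyloxy)phenyl]-8-prenyl-5-(triisopropylsilyloxy)chroman (2,4-cis 4-methoxyflavan), via dimethyl acetal 9 (not isolated), via O-methyl oxocarbenium ion 10 (not isolated)
Conditions: confined chiral imidodiphosphorimidate Brønsted acid (two 3,3'-diaryl-BINOL units, N-triflyl groups; 5 mol %), HC(OMe)3 (1.5 equiv), CHCl3, −40 → −20 °C, slow addition of 8; Et3N quench at low temperature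
Reagents that add atoms: trimethyl orthoformate, COC(OC)OC
Why: Proposed new method: the acid turns 5 and the orthoformate into acetal 9 and, by loss of methanol, into the O-methyl oxocarbenium ion 10, a protonated 4-methoxy ortho-quinone methide paired with the chiral anion; the CH2 terminus of 8 attacks C4 and the C2 cation that develops, stabilised by the para-methoxy group of ring B, is captured by the phenol oxygen. The closest known reactions are the achiral acid-promoted coupling of salicylaldehydes, HC(OMe)3 and styrenes to 2,4-cis 4-methoxyflavans and chiral Brønsted acid catalysed cycloadditions of ortho-quinone methides with styrenes. Ring C closes as a six-membered ring in the second bond-forming event of this asynchronous inverse-electron-demand hetero-[4+2], by O1 adding to C2 (formally a 6-endo attack on the styrene π bond). C2 is set by the confined counteranion, which must leave only one face of the ion pair open to the styrene, and C4 follows from the endo-type arrangement that places aryl and methoxy cis and is erased later. The step needs regioselectivity, secured by the benzylic cation at C2; the correct phenol oxygen, secured by the silyl ether on the other ortho oxygen so that the oxygen next to the prenyl group becomes O1; and chemoselectivity for the oxocarbenium ion over protonation of the prenyl alkene or of 8, for which low temperature, catalytic acid and slow addition of 8 are used.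

Step 7
Reactants: 11 (2S,4S)-2,4-cis 4-methoxyflavan
Product: 12 (2S)-7-methoxy-2-[4-methoxy-3-(triisopropylsilyloxy)phenyl]-8-prenyl-5-(triisopropylsilyloxy)chroman-4-ol (mixture of C4 epimers)
Conditions: pyridinium p-toluenesulfonate (cat.), acetone/H2O (4:1), rt, high dilution
Reagents that add atoms: water, O
Why: SN1 solvolysis of a benzylic methyl ether whose C4 cation is stabilised by the three oxygen donors of ring A, driven to the alcohol by the large excess of water; C2 is not involved and keeps its configuration, and the loss of C4 configuration is of no consequence.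

Step 8
Reactants: 12 (2S)-flavan-4-ol (C4 epimers)
Product: 13 (2S)-7-methoxy-2-[4-methoxy-3-(triisopropylsilyloxy)phenyl]-8-prenyl-5-(triisopropylsilyloxy)chroman-4-one
Conditions: Dess–Martin periodinane, pyridine, CH2Cl2, 0 °C
Reagents that add atoms: none
Why: Dess–Martin oxidation of a secondary benzylic alcohol under near-neutral conditions, which brings both C4 epimers to one ketone without ionising C4 and without touching the prenyl alkene, the silyl ethers or C2.

Step 9
Reactants: 13 (2S)-flavanone bis-silyl ether
Product: 14 (2S)-5-hydroxy-2-(3-hydroxy-4-methoxyphenyl)-7-methoxy-8-prenylchroman-4-one (CNP0228678.1)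
Conditions: TBAF/AcOH (1:1, excess), THF, 0 °C → rt
Reagents that add atoms: none
Why: Fluoride cleavage of both aryl silyl ethers, with acetic acid buffering so that no phenoxide or C3 enolate builds up and the retro-oxa-Michael opening to the chalcone, which would racemise C2, is avoided.

**Compound list**

1 | 2,4,6-trihydroxybenzaldehyde | O=Cc1c(O)cc(O)cc1O | starting material
2 | prenyl bromide (1-bromo-3-methylbut-2-ene) | CC(C)=CCBr | starting material
3 | 2,4,6-trihydroxy-3-prenylbenzaldehyde | O=Cc1c(O)c(CC=C(C)C)c(O)cc1O | intermediate
4 | 2,6-dihydroxy-4-methoxy-3-prenylbenzaldehyde | O=Cc1c(O)c(CC=C(C)C)c(OC)cc1O | intermediate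
5 | 2-hydroxy-4-methoxy-3-prenyl-6-(triisopropylsilyloxy)benzaldehyde | O=Cc1c(O)c(CC=C(C)C)c(OC)cc1O[Si](C(C)C)(C(C)C)C(C)C | intermediate
6 | isovanillin (3-hydroxy-4-methoxybenzaldehyde) | COc1ccc(C=O)cc1O | starting material
7 | 4-methoxy-3-(triisopropylsilyloxy)benzaldehyde | COc1ccc(C=O)cc1O[Si](C(C)C)(C(C)C)C(C)C | intermediate
8 | 4-methoxy-3-(triisopropylsilyloxy)styrene | C=Cc1ccc(OC)c(O[Si](C(C)C)(C(C)C)C(C)C)c1 | intermediate
9 | dimethyl acetal of 5 (not isolated) | COC(OC)c1c(O)c(CC=C(C)C)c(OC)cc1O[Si](C(C)C)(C(C)C)C(C)C | intermediate
10 | O-methyl oxocarbenium ion of 5, a protonated 4-methoxy ortho-quinone methide, counterion the catalyst anion (not isolated) | C[O+]=Cc1c(O)c(CC=C(C)C)c(OC)cc1O[Si](C(C)C)(C(C)C)C(C)C | intermediate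
11 | (2S,4S)-4,7-dimethoxy-2-[4-methoxy-3-(triisopropylsilyloxy)phenyl]-8-prenyl-5-(triisopropylsilyloxy)chroman | CO[C@H]1C[C@@H](c2ccc(OC)c(O[Si](C(C)C)(C(C)C)C(C)C)c2)Oc2c(CC=C(C)C)c(OC)cc(O[Si](C(C)C)(C(C)C)C(C)C)c21 | intermediate
12 | (2S)-7-methoxy-2-[4-methoxy-3-(triisopropylsilyloxy)phenyl]-8-prenyl-5-(triisopropylsilyloxy)chroman-4-ol, C4 epimers (C4 left undefined) | OC1C[C@@H](c2ccc(OC)c(O[Si](C(C)C)(C(C)C)C(C)C)c2)Oc2c(CC=C(C)C)c(OC)cc(O[Si](C(C)C)(C(C)C)C(C)C)c21 | intermediate
13 | (2S)-7-methoxy-2-[4-methoxy-3-(triisopropylsilyloxy)phenyl]-8-prenyl-5-(triisopropylsilyloxy)chroman-4-one | O=C1C[C@@H](c2ccc(OC)c(O[Si](C(C)C)(C(C)C)C(C)C)c2)Oc2c(CC=C(C)C)c(OC)cc(O[Si](C(C)C)(C(C)C)C(C)C)c21 | intermediate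
14 | (2S)-5-hydroxy-2-(3-hydroxy-4-methoxyphenyl)-7-methoxy-8-prenylchroman-4-one (CNP0228678.1) | COc1ccc([C@@H]2CC(=O)c3c(O)cc(OC)c(CC=C(C)C)c3O2)cc1O | target

**Step count**

Total step count: 9. Longest linear sequence: 7 steps (steps 1, 2, 3, 6, 7, 8, 9).

**Steps most likely to fail**

1. Step 6 (proposed new method). The facial discrimination inside the ion pair may be weak, because the cation is strongly stabilised and flanked by a bulky silyl ether. The acid may also add the free phenol across the neighbouring prenyl alkene, or start cationic oligomerisation of the styrene. The fallback uses known chemistry and sets out from 5 and 8. The coupling is run with an achiral acid, Sc(OTf)3 with HC(OMe)3 in CH2Cl2 at rt, the established three-component route to 2,4-cis 4-methoxyflavans. It passes through 9 and 10 again and should give the racemic 2,4-cis 4-methoxyflavan F1. Hydrolysis under the conditions of step 7 should give the racemic flavan-4-ol F2, and Dess–Martin oxidation the racemic flavanone bis-silyl ether F3. Preparative chromatography on a polysaccharide chiral stationary phase should then separate 13 from its enantiomer, the (2R)-flavanone bis-silyl ether F4. The route is rejoined at 13.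

2. Step 7. The C4 cation may lose a proton from C3 to give the flav-3-ene, or may be trapped by the electron-rich C6 of ring A of a second molecule (self-condensation) instead of by water. The fallback sets out from 11 and changes the mode of activation from ionisation to hydride abstraction: DDQ (1.1 equiv) in CH2Cl2/pH 7 buffer at 0 °C should remove hydride from C4, water adds to the resulting methoxy-stabilised cation, and the hemiketal collapses to the ketone. This gives 13 directly and bypasses 12, so the route is rejoined at 13. The reaction must be stopped early so that the benzylic-allylic CH2 of the prenyl group is not attacked. New compounds on this path: none F0.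

3. Step 1. O-alkylation and double C-alkylation of the ambident phenoxide may compete with the single C-prenylation. The fallback sets out from 1 and installs the side chain by a sigmatropic shift instead of direct alkylation. Methylation of the C4 hydroxyl (Me2SO4, K2CO3, acetone) should give 2,6-dihydroxy-4-methoxybenzaldehyde F5. Mono-O-allylation (allyl bromide, K2CO3, acetone) should give 2-(allyloxy)-6-hydroxy-4-methoxybenzaldehyde F6. Aromatic Claisen rearrangement (N,N-diethylaniline, 190 °C) moves the allyl group to the only free ortho carbon and should give 3-allyl-2,6-dihydroxy-4-methoxybenzaldehyde F7. Olefin cross-metathesis with 2-methyl-2-butene (second-generation Grubbs catalyst, (H2IMes)(PCy3)Cl2Ru=CHPh, CH2Cl2, 40 °C) should then give 4. The route is rejoined at 4, which replaces steps 1 and 2.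

**Further compounds**

F1 | step 6 | racemic 2,4-cis-4,7-dimethoxy-2-[4-methoxy-3-(triisopropylsilyloxy)phenyl]-8-prenyl-5-(triisopropylsilyloxy)chroman (racemate, relative configuration cis) | COC1CC(c2ccc(OC)c(O[Si](C(C)C)(C(C)C)C(C)C)c2)Oc2c(CC=C(C)C)c(OC)cc(O[Si](C(C)C)(C(C)C)C(C)C)c21
F2 | step 6 | racemic 7-methoxy-2-[4-methoxy-3-(triisopropylsilyloxy)phenyl]-8-prenyl-5-(triisopropylsilyloxy)chroman-4-ol (C4 epimers) | OC1CC(c2ccc(OC)c(O[Si](C(C)C)(C(C)C)C(C)C)c2)Oc2c(CC=C(C)C)c(OC)cc(O[Si](C(C)C)(C(C)C)C(C)C)c21
F3 | step 6 | racemic 7-methoxy-2-[4-methoxy-3-(triisopropylsilyloxy)phenyl]-8-prenyl-5-(triisopropylsilyloxy)chroman-4-one | O=C1CC(c2ccc(OC)c(O[Si](C(C)C)(C(C)C)C(C)C)c2)Oc2c(CC=C(C)C)c(OC)cc(O[Si](C(C)C)(C(C)C)C(C)C)c21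
F4 | step 6 | (2R)-7-methoxy-2-[4-methoxy-3-(triisopropylsilyloxy)phenyl]-8-prenyl-5-(triisopropylsilyloxy)chroman-4-one | O=C1C[C@H](c2ccc(OC)c(O[Si](C(C)C)(C(C)C)C(C)C)c2)Oc2c(CC=C(C)C)c(OC)cc(O[Si](C(C)C)(C(C)C)C(C)C)c21
F0 | step 7 | none | none
F5 | step 1 | 2,6-dihydroxy-4-methoxybenzaldehyde | O=Cc1c(O)cc(OC)cc1O
F6 | step 1 | 2-(allyloxy)-6-hydroxy-4-methoxybenzaldehyde | C=CCOc1cc(OC)cc(O)c1C=O
F7 | step 1 | 3-allyl-2,6-dihydroxy-4-methoxybenzaldehyde | C=CCc1c(OC)cc(O)c(C=O)c1O
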